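Early in the elm run the free monomer falls almost as a first-order decay, so the thing to watch is the log-conversion, the logarithm of charged over remaining free monomer.

| flask | free monomer | transfer agent | initiator | temperature | remark | time |
|---|---|---|---|---|---|---|
| elm | 0.040 M | 2 mM | 2 mol% | 15 °C | run made earlier |  |
| amber | 0.020 M | 2.00 mM | 2 mol% | 15 °C |  | 4.0 h |
| grey | 0.020 M | 2.00 mM | 2 mol% | 0 °C |  | 4.0 h |
| violet | 0.020 M | 2.00 mM | 2 mol% | −15 °C |  | 4.0 h |
| blue | 0.020 M | 2.00 mM | 2 mol% | −30 °C |  | 4.0 h |

elm run (percent of the free monomer charged): time / min: monomer in chains / % = 4.00: 19.3; 8.00: 33.1; 12.0: 43.4; 15.0: 47.5; 20.0: 55.6; 25.0: 62.4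

(each reading ± 1 percentage point)

- the earlier runs do not show what temperature does; that part of a forecast is a guess
- no earlier run changes the charge of initiator; that part of a forecast is a guess

- the flask that comes out highest in amount of monomer in chains, in percent of the free monomer charged, or "all alike" when all lie within 1.5 percentage points (amber / grey / violet / blue / all alike)
- monomer in chains at the end, in percent of the free monomer charged, amber
- monomer in chains at the end, in percent of the free monomer charged, grey
- monomer in chains at the end, in percent of the free monomer charged, violet
- monomer in chains at the end, in percent of the free monomer charged, blue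

For whoever takes over the bench: in the elm run the log-conversion climbs at 0.0502 min⁻¹ up to the second reading but at 0.0315 min⁻¹ from the third reading to the last, and these are readings with their scatter. The limiting reagent is the initiator, 0.400 mM in amber, less than the 2.00 mM of transfer agent. This reckoning takes each initiator to make one living end, and takes the transfer agent to remove ends at a pseudo-first-order rate. The sag in elm then reads as a death rate of 0.0323 min⁻¹, a lifetime of 31.0 min.

Initial slope over death rate gives 1.77 for elm and 0.885 for amber, with half the initiator. This is the reach: the log-conversion at which a flask stops once its living ends are gone, proportional to initiator charged at fixed temperature and transfer agent. Amber should therefore stand near 58.7 %, and since 4.0 h is longer than the lifetime, extra time should add little. The initiator weighing is not to be disturbed, since in this reckoning the reach is proportional to it. Temperature is unread, so this reckoning commits to no number for grey, violet or blue.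

The forecast, which differs from this reckoning on amber, gives 51 % for amber, 70 % for grey, 47 % for violet and 17 % for blue, with grey highest: “Amber is equilibrium-limited and blue is kinetically limited”.

Amber gives 57.9 %, violet 49.5 % and blue 20.7 %, and grey comes highest at 67.4 %. At 4.00 h amber holds 3.61 × 10⁻⁴ M of dead chain and 3.85 × 10⁻⁵ M of spent initiator, with 3.21 × 10⁻⁷ M of living end. Its log-conversion is 0.865, against the reach of 0.885.

    free monomer + initiator → living end + monomer in chains (k = 28.0 M⁻¹ min⁻¹, Ea = 41.0 kJ mol⁻¹)
    free monomer + living end → monomer in chains + living end, rate k2*[living end]*[free monomer] (k = 27.0 M⁻¹ min⁻¹, Ea = 44.0 kJ mol⁻¹)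
    living end + transfer agent → dead chain (kL = 4.30 M⁻¹ min⁻¹, Ea = 61.0 kJ mol⁻¹)
    initiator → spent initiator (k = 0.0240 min⁻¹, Ea = 80.0 kJ mol⁻¹)
    (constants at 0 °C)

Blue ends at a log-conversion of 0.232 with 3.71 × 10⁻⁴ M of living end still there, short of its reach; this reckoning keeps that part of the reach the same at fixed temperature, transfer agent and time. Since the reach is proportional to initiator, the neighbour of blue with 3.4 mol% should reach 0.395, or 32.6 %. That neighbour of blue, computed, gives 32.6 %.

(The data stem from a simulated flask on assumed constants, and the scatter is random.)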